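In a closed stirred flask, a plug-flow tube and a stirred tank, 5.0 mM of substrate is charged, and I keep a ledger of where each mole goes.

| flask | substrate | remark | time |
|---|---|---|---|
| autumn | 5 mM | run made earlier |  |
| summer | 3.4 mM | run made earlier |  |
| noon | 7.5 mM | run made earlier |  |
| zeta | 5.0 mM | everything together in a closed stirred flask, run for 2.0 min | 2.0 min |
| eta | 5.0 mM | plug flow through a tube for 2.0 min, no back-mixing | 2.0 min |
| alpha | 5.0 mM | one stirred flow tank at steady state, fed with the mixture as stated, mean residence time 2.0 min |  |

| run | time / s | target / % | side product / % |
|---|---|---|---|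
| autumn | 15.0 | 48.1 | 26.0 |
| autumn | 30.0 | 51.2 | 28.5 |
| autumn | 50.0 | 50.4 | 32.1 |
| autumn | 60.0 | 49.6 | 32.3 |
| autumn | 80.0 | 47.5 | 33.4 |
| autumn | 90.0 | 47.0 | 33.5 |
| autumn | 120 | 44.1 | 34.2 |
| summer | 10.0 | 47.1 | 25.5 |
| summer | 20.0 | 51.8 | 28.5 |
| summer | 30.0 | 52.0 | 30.2 |
| summer | 50.0 | 50.9 | 32.2 |
| summer | 80.0 | 48.0 | 33.3 |
| summer | 90.0 | 46.9 | 34.2 |
| summer | 120 | 43.3 | 33.1 |
| noon | 10.0 | 44.1 | 24.4 |
| noon | 15.0 | 47.3 | 25.1 |
| noon | 20.0 | 49.0 | 26.6 |
| noon | 30.0 | 49.0 | 28.7 |
| noon | 50.0 | 49.0 | 29.6 |
| noon | 80.0 | 48.0 | 32.1 |
| noon | 120 | 44.9 | 33.4 |

(standard deviation of a reading: 0.5 percentage points)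

- the stated concentrations are those of everything mixed, before any reaction; amounts are the same in each set-up
- the numbers in the tables scatter with a standard deviation of 0.5 percentage points
- the earlier runs were made in a closed, stirred flask
- a reading or a percentage of target counts all its forms, free or not

- the set-up with the highest share of target in all that became target or side product or isomer of the product, at the outlet or at the end ("none" if the first two lie within 2 percentage points) (zeta / eta / alpha / none)
- share of target in all that became target or side product or isomer of the product, at the outlet or at the end, zeta
- share of target in all that became target or side product or isomer of the product, at the outlet or at the end, eta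
- share of target in all that became target or side product or isomer of the product, at the outlet or at the end, alpha

The earliest autumn reading, at 15.0 s, gives target T over side product Q as ρ = 1.85, and I read this as the split of converted substrate. The first-pass share, the selectivity f = ρ/(1+ρ), is then 64.9 %.

The autumn run at 120 s has zeta's charge and time, so I close its books there. Target stands at 44.1 % and side product at 34.2 %. Isomer, taken as ρQ − T, is 19.2 %, and I book the remaining 2.53 % as unconverted, an estimate that carries the scatter of the readings. By this estimate isomer has taken a lost fraction of 30.3 % of the target made, and the share is f times what remains, 45.2 %. A plug in the tube ages as the closed flask does, so I give zeta and eta this value.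

The tank's mean residence time equals that time, but its ages spread. If the loss is first-order, with L = −ln(1 − lost fraction) = 0.361, the kept fraction becomes 1/(1+L) and the share 47.7 %. That lies 2.5 percentage points above the closed flask, just past the margin of 2 points, so I name alpha, narrowly, given the scatter of 0.5 points.

The forecast gives 45.5 % for zeta, 45.5 % for eta and 46 % for alpha, and says “The difference is under 2 points”, hence none. On the tank and the winner it differs from my reckoning.

The flask gives 45.1 % for zeta, 45.1 % for eta and 52.8 % for alpha, so the best is alpha.

    substrate → target (k = 0.230 s⁻¹)
    substrate → side product (k = 0.120 s⁻¹)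
    substrate + target ⇌ idle adduct, settled at all times (K = 5700 M⁻¹)
    target ⇌ isomer of the product (K = 0.610, k = 0.00840 s⁻¹)

Substrate's half-lives on its two routes, 0.050 min to target and 0.096 min to side product, are far shorter than the 1.4 min of free target going to isomer, forward rate with the way back not counted. Held against f, which remains a reading, the shares put the lost fraction at 18.6 % in alpha and 30.5 % in zeta, and in zeta left for 20.0 min at 37.1 %.

The numbers in the tables come from a simulation for an exercise, and the scatter is random.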